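**Plan** (germacrane numbering: ring C1–C10; C11 = butenolide α-carbon, C12 = lactone C=O, C13 = CH2OAc, C14 = exocyclic CH2 on C10, C15 = CH3 on C4)
1. Cuts, in order: side-chain O–Si; C6–C7 together with O6–C12 in one event; the oxygens of the 1,2- and 4,5-epoxides; C1=C2; C10=C14; the C8–O ester; C11–C13 and C7–I; C7–C8.
2. Enabling feature: C7 is both a ring atom of the ten-membered carbocycle and the β-carbon of the butenolide, and C6 is the lactone carbinol carbon next to the 4,5-epoxide. An aldehyde at C6 and a (Z)-β-iodo enoate (I on C7, ester C12 cis to it) therefore close both rings at once.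
3. Forward: the C7–C14 part comes from pent-4-enal and methyl propiolate (alkynylation, iodo-aldol, acylations, alkene cleavage, methylenation). The C2–C6 part comes from 4-bromobut-1-yne (carboalumination). They are joined by a Z-selective Wittig reaction (C1=C2), followed by two reagent-controlled epoxidations and oxidation.
4. Step 17 then forms the ten-membered ring and the butenolide together; desilylation ends the route.
5. Stereochemistry: C8 from the zinc/ProPhenol alkynylation; C4 and C5 from Sharpless epoxidation; C1 and C2 from Shi epoxidation of the Z-diene; C6 in the key step by 1,2-induction from the epoxide. Alkene geometries come from syn-carboalumination (E), salt-free Wittig (Z) and the hydroxyl-directed iodo-aldol (Z).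

Key step: step 17

Remark: the sense of induction of the ProPhenol ligand and of the Shi ketone is assigned from the usual facial models; the enantiomer of each that gives the configuration drawn is the one meant.

Step 1
Reactants: 1 ethyl 2-(hydroxymethyl)acrylate
Product: 2 ethyl 2-(((tert-butyldimethylsilyl)oxy)methyl)acrylate
Conditions: TBSCl, imidazole, CH2Cl2, 0 °C to rt
Reagents that add atoms: tert-butyldimethylsilyl chloride, C[Si](C)(Cl)C(C)(C)C
Why: Imidazole-mediated silylation of the primary hydroxyl masks the side-chain alcohol for the whole route.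

Step 2
Reactants: 2 ethyl 2-(((tert-butyldimethylsilyl)oxy)methyl)acrylate
Product: 3 2-(((tert-butyldimethylsilyl)oxy)methyl)acrylic acid
Conditions: LiOH, THF/H2O, 0 °C to rt; then 1 M HCl to pH 4
Reagents that add atoms: lithium hydroxide, [Li+].[OH-]
Why: Ester saponification (acyl–oxygen cleavage) should free the acid while the TBS ether survives and the 2-substituted acrylate resists hydroxide addition.

Step 3
Reactants: 4 pent-4-enal; 5 methyl propiolate
Product: 6 methyl (S)-4-hydroxyoct-7-en-2-ynoate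
Conditions: Me2Zn, (R,R)-ProPhenol (10 mol %), Ph3P=O (20 mol %), toluene, 4 °C
Reagents that add atoms: none
Why: Catalytic asymmetric alkynylation by the dinuclear zinc–ProPhenol complex adds the zinc propiolate to one aldehyde face and sets C8 as (S).

Step 4
Reactants: 6 methyl (S)-4-hydroxyoct-7-en-2-ynoate
Product: 7 methyl (2Z,4S)-4-hydroxy-2-(hydroxymethyl)-3-iodoocta-2,7-dienoate
Conditions: Et2AlI (2.2 equiv), CH2Cl2, −40 to 0 °C; CH2O (monomer from cracked paraformaldehyde), −78 to 0 °C; aq. NaHCO3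
Reagents that add atoms: diethylaluminium iodide, CC[Al](I)CC; formaldehyde, C=O
Why: Iodide adds to C7 of the aluminium-bound ynoate and the β-iodoallenolate captures formaldehyde at C11 (β-iodo Baylis–Hillman, or halo-aldol, reaction); formaldehyde bound to the C8 aluminium alkoxide should be delivered syn to C8, which puts CH2OH cis to C8 and iodine cis to the ester (2Z), while any 2E isomer lactonizes onto O8 and is separated.

Step 5
Reactants: 7 methyl (2Z,4S)-4-hydroxy-2-(hydroxymethyl)-3-iodoocta-2,7-dienoate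
Product: 8 methyl (2Z,4S)-2-(acetoxymethyl)-4-hydroxy-3-iodoocta-2,7-dienoate
Conditions: AcCl (1.05 equiv), 2,4,6-collidine, CH2Cl2, −78 °C
Reagents that add atoms: acetyl chloride, CC(Cl)=O
Why: Acetylation with a hindered base at low temperature should select the primary allylic hydroxyl over the secondary C8 hydroxyl next to the tetrasubstituted alkene.

Step 6
Reactants: 8 methyl (2Z,4S)-2-(acetoxymethyl)-4-hydroxy-3-iodoocta-2,7-dienoate; 3 2-(((tert-butyldimethylsilyl)oxy)methyl)acrylic acid
Product: 9 methyl (2Z,4S)-2-(acetoxymethyl)-4-((2-(((tert-butyldimethylsilyl)oxy)methyl)acryloyl)oxy)-3-iodoocta-2,7-dienoate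
Conditions: DCC, DMAP (cat.), CH2Cl2, 0 °C to rt
Reagents that add atoms: none
Why: Steglich esterification acylates the remaining secondary alcohol with retention at C8 and installs the final side chain in protected form; the C12 ester is trans to C8 and cannot lactonize.

Step 7
Reactants: 9 methyl (2Z,4S)-2-(acetoxymethyl)-4-((2-(((tert-butyldimethylsilyl)oxy)methyl)acryloyl)oxy)-3-iodoocta-2,7-dienoate
Product: 11 methyl (2Z,4S)-2-(acetoxymethyl)-4-((2-(((tert-butyldimethylsilyl)oxy)methyl)acryloyl)oxy)-3-iodo-7-oxohept-2-enoate, via vicinal diol 10 (not isolated)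
Conditions: OsO4 (2 mol %), NaIO4, 2,6-lutidine, dioxane/H2O, rt
Reagents that add atoms: sodium periodate, [Na+].[O-]I(=O)(=O)=O (terminal oxidant; the oxygen is delivered through osmium tetroxide, O=[Os](=O)(=O)=O)
Why: Lemieux–Johnson cleavage; OsO4 should dihydroxylate only the monosubstituted electron-rich alkene (acrylate and iodoenoate are electron-poor and hindered) and periodate cleaves the diol to the C1 aldehyde.

Step 8
Reactants: 11 methyl (2Z,4S)-2-(acetoxymethyl)-4-((2-(((tert-butyldimethylsilyl)oxy)methyl)acryloyl)oxy)-3-iodo-7-oxohept-2-enoate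
Product: 13 methyl (2Z,4S)-2-(acetoxymethyl)-4-((2-(((tert-butyldimethylsilyl)oxy)methyl)acryloyl)oxy)-6-formyl-3-iodohepta-2,6-dienoate, via Mannich base 12 (not isolated)
Conditions: Me2N=CH2 I (Eschenmoser's salt), Et3N, CH2Cl2, rt
Reagents that add atoms: N,N-dimethylmethylideneammonium iodide, C=[N+](C)C.[I-]
Why: Mannich reaction of the aldehyde enol with the iminium salt and β-elimination of dimethylamine (Eschenmoser methylenation) install C14 on C10, the only enolizable position.

Step 9
Reactants: 14 4-bromobut-1-yne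
Product: 16 methyl (E)-5-bromo-3-methylpent-2-enoate, via alkenylalane 15 (not isolated)
Conditions: Me3Al, Cp2ZrCl2 (25 mol %), CH2Cl2, 0 °C to rt; then ClCO2Me, 0 °C to rt
Reagents that add atoms: trimethylaluminium, C[Al](C)C; methyl chloroformate, COC(Cl)=O
Why: Zirconium-catalysed syn-carboalumination (Negishi) places methyl on the internal carbon cis to aluminium, and acylation of the alkenylalane with retention fixes the E-trisubstituted C4=C5 alkene with C15.

Step 10
Reactants: 16 methyl (E)-5-bromo-3-methylpent-2-enoate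
Product: 17 (E)-5-bromo-3-methylpent-2-en-1-ol
Conditions: i-Bu2AlH (2.2 equiv), CH2Cl2, −78 °C
Reagents that add atoms: none
Why: 1,2-Reduction of the enoate at low temperature gives the allylic alcohol and should leave the primary bromide and the alkene geometry untouched.

Step 11
Reactants: 17 (E)-5-bromo-3-methylpent-2-en-1-ol
Product: 18 (E)-((5-bromo-3-methylpent-2-en-1-yl)oxy)triethylsilane
Conditions: TESCl, imidazole, CH2Cl2, 0 °C
Reagents that add atoms: chlorotriethylsilane, CC[Si](Cl)(CC)CC
Why: Silylation gives an ether that survives ylide chemistry and is labile enough to be removed later beside the TBS ether.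

Step 12
Reactants: 18 (E)-((5-bromo-3-methylpent-2-en-1-yl)oxy)triethylsilane
Product: 19 (E)-(3-methyl-5-((triethylsilyl)oxy)pent-3-en-1-yl)triphenylphosphonium bromide
Conditions: PPh3, MeCN, 80 °C
Reagents that add atoms: triphenylphosphine, c1ccc(cc1)P(c1ccccc1)c1ccccc1
Why: SN2 quaternization of triphenylphosphine by the primary homoallylic bromide gives the Wittig salt.

Step 13
Reactants: 19 (E)-(3-methyl-5-((triethylsilyl)oxy)pent-3-en-1-yl)triphenylphosphonium bromide; 13 methyl (2Z,4S)-2-(acetoxymethyl)-4-((2-(((tert-butyldimethylsilyl)oxy)methyl)acryloyl)oxy)-6-formyl-3-iodohepta-2,6-dienoate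
Product: 22 methyl (2Z,4S,7Z,10E)-2-(acetoxymethyl)-4-((2-(((tert-butyldimethylsilyl)oxy)methyl)acryloyl)oxy)-12-hydroxy-3-iodo-10-methyl-6-methylidenedodeca-2,7,10-trienoate, via phosphonium ylide 20 (not isolated), via silyl ether 21 (not isolated)
Conditions: KN(SiMe3)2 (1.0 equiv), THF, −78 °C; add 13, −78 to −20 °C; then PPTS, MeOH, 0 °C
Reagents that add atoms: none
Why: Salt-free Wittig olefination of the non-stabilized ylide with the α-branched enal should pass through the cis-oxaphosphetane to the (Z)-C1=C2 bond of the 1,3-diene, and mild acidic methanolysis then removes only the primary triethylsilyl ether.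

Step 14
Reactants: 22 methyl (2Z,4S,7Z,10E)-2-(acetoxymethyl)-4-((2-(((tert-butyldimethylsilyl)oxy)methyl)acryloyl)oxy)-12-hydroxy-3-iodo-10-methyl-6-methylidenedodeca-2,7,10-trienoate
Product: 23 methyl (2Z,4S,7Z)-2-(acetoxymethyl)-4-((2-(((tert-butyldimethylsilyl)oxy)methyl)acryloyl)oxy)-9-((2R,3R)-3-(hydroxymethyl)-2-methyloxiran-2-yl)-3-iodo-6-methylidenenona-2,7-dienoate
Conditions: Ti(OiPr)4, D-(−)-diethyl tartrate, t-BuOOH, 4 Å sieves, CH2Cl2, −20 °C
Reagents that add atoms: tert-butyl hydroperoxide, CC(C)(C)OO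
Why: Sharpless asymmetric epoxidation of the geraniol-type (E)-allylic alcohol; with D-(−)-tartrate the titanium-bound peroxide should give the (2R,3R)-epoxy alcohol, that is C4 (R) and C5 (R), and only the allylic-alcohol alkene reacts.

Step 15
Reactants: 23 methyl (2Z,4S,7Z)-2-(acetoxymethyl)-4-((2-(((tert-butyldimethylsilyl)oxy)methyl)acryloyl)oxy)-9-((2R,3R)-3-(hydroxymethyl)-2-methyloxiran-2-yl)-3-iodo-6-methylidenenona-2,7-dienoate
Product: 24 methyl (2Z,4S)-2-(acetoxymethyl)-4-((2-(((tert-butyldimethylsilyl)oxy)methyl)acryloyl)oxy)-6-((2R,3S)-3-(((2R,3R)-3-(hydroxymethyl)-2-methyloxiran-2-yl)methyl)oxiran-2-yl)-3-iodohepta-2,6-dienoate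
Conditions: Shi D-glucose-derived N-aryl oxazolidinone ketone (30 mol %), KHSO5 (Oxone), K2CO3, Bu4NHSO4, MeCN/dimethoxymethane/aq. buffer (pH about 10), −10 to 0 °C
Reagents that add atoms: potassium peroxymonosulfate, [K+].[O-]S(=O)(=O)OO (oxygen delivered through the ketone-derived dioxirane)
Why: Shi epoxidation; the dioxirane should react through a spiro transition state with the cis-disubstituted alkene of the conjugated diene (vinyl group next to the oxazolidinone) and give the cis-vinyl epoxide with C1 (R) and C2 (S) stereospecifically, leaving the 1,1-disubstituted and electron-poor alkenes.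

Step 16
Reactants: 24 methyl (2Z,4S)-2-(acetoxymethyl)-4-((2-(((tert-butyldimethylsilyl)oxy)methyl)acryloyl)oxy)-6-((2R,3S)-3-(((2R,3R)-3-(hydroxymethyl)-2-methyloxiran-2-yl)methyl)oxiran-2-yl)-3-iodohepta-2,6-dienoate
Product: 25 methyl (2Z,4S)-2-(acetoxymethyl)-4-((2-(((tert-butyldimethylsilyl)oxy)methyl)acryloyl)oxy)-6-((2R,3S)-3-(((2R,3S)-3-formyl-2-methyloxiran-2-yl)methyl)oxiran-2-yl)-3-iodohepta-2,6-dienoate
Conditions: Dess–Martin periodinane, NaHCO3, CH2Cl2, 0 °C to rt
Reagents that add atoms: none
Why: Buffered Dess–Martin oxidation should convert the primary epoxy alcohol to the α,β-epoxy aldehyde without epimerization or epoxide opening.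

Step 17
Reactants: 25 methyl (2Z,4S)-2-(acetoxymethyl)-4-((2-(((tert-butyldimethylsilyl)oxy)methyl)acryloyl)oxy)-6-((2R,3S)-3-(((2R,3S)-3-formyl-2-methyloxiran-2-yl)methyl)oxiran-2-yl)-3-iodohepta-2,6-dienoate
Product: 27 O-TBS ether of the target (macrocyclic butenolide), via hydroxy ester 26 (not isolated)
Conditions: CrCl2 (10 equiv), NiCl2 (10 mol %), degassed DMSO/THF, slow addition to 0.003 M, rt; aq. ethylenediamine work-up, then silica gel or PPTS (cat.) to complete lactonization
Reagents that add atoms: none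
Why: Zerovalent nickel (formed from NiCl2 by divalent chromium) inserts into the C7–I bond, transmetalation gives a trivalent alkenylchromium with retention of the C7=C11 geometry, and its addition to the C6 aldehyde forms the C6–C7 bond; the chromium alkoxide, held cis to the C12 methyl ester, then acylates and releases methanol (Nozaki–Hiyama–Kishi reaction with lactonization, the closest known types being medium-ring NHK closures and butenolide formation from (Z)-3-iodoacrylates and aldehydes). The ten-membered carbocycle closes by 10-exo-trig addition of C7 to the C6 carbonyl, preorganized by the cis-1,2-epoxide turn, the trans-4,5-epoxide and the sp2 centres C7 and C10, and the butenolide closes by 5-exo-trig attack of O6 on C12. The one new stereocentre, C6, is controlled by the adjacent oxirane carbon C5: the C15 methyl, cis to the formyl group, disfavours the rotamer in which the carbonyl oxygen eclipses C4 (allylic 1,3-type strain), and attack anti to the C5–O bond (Felkin–Anh polar model) on the remaining bisected rotamer should give the 5,6-syn relationship, that is (6S), which is also the sense that lets the ring adopt the H5/H6-anti conformation typical of 4,5-epoxygermacranolides. The step needs ring closure over oligomerization (high dilution, slow addition), addition to the aldehyde only (organochromium reagents tolerate esters, acrylates and epoxides), and retention of alkene geometry so that only the C12 ester can lactonize.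

Step 18
Reactants: 27 O-TBS ether of the target
Product: 28 target, (1R,2S,4R,5R,6S,8S)-13-acetoxy-1,2:4,5-diepoxy-8-((2-(hydroxymethyl)acryloyl)oxy)germacra-7(11),10(14)-dien-12,6-olide
Conditions: Bu4NF/AcOH (1:1), THF, 0 °C to rt
Reagents that add atoms: none
Why: Fluoride buffered with acetic acid cleaves the primary silyl ether (Si–F bond formation) under near-neutral conditions that should leave both epoxides, the allylic acetate, the acrylate and the butenolide intact.

**Compound list**
1 | ethyl 2-(hydroxymethyl)acrylate | C=C(CO)C(=O)OCC | starting material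
2 | ethyl 2-(((tert-butyldimethylsilyl)oxy)methyl)acrylate | C=C(CO[Si](C)(C)C(C)(C)C)C(=O)OCC | intermediate
3 | 2-(((tert-butyldimethylsilyl)oxy)methyl)acrylic acid | C=C(CO[Si](C)(C)C(C)(C)C)C(=O)O | intermediate
4 | pent-4-enal | C=CCCC=O | starting material
5 | methyl propiolate | C#CC(=O)OC | starting material
6 | methyl (S)-4-hydroxyoct-7-en-2-ynoate | O[C@@H](CCC=C)C#CC(=O)OC | intermediate
7 | methyl (2Z,4S)-4-hydroxy-2-(hydroxymethyl)-3-iodoocta-2,7-dienoate | O[C@@H](CCC=C)/C(I)=C(\CO)C(=O)OC | intermediate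
8 | methyl (2Z,4S)-2-(acetoxymethyl)-4-hydroxy-3-iodoocta-2,7-dienoate | O[C@@H](CCC=C)/C(I)=C(\COC(C)=O)C(=O)OC | intermediate
9 | methyl (2Z,4S)-2-(acetoxymethyl)-4-((2-(((tert-butyldimethylsilyl)oxy)methyl)acryloyl)oxy)-3-iodoocta-2,7-dienoate | C=C(CO[Si](C)(C)C(C)(C)C)C(=O)O[C@@H](CCC=C)/C(I)=C(\COC(C)=O)C(=O)OC | intermediate
10 | 7,8-diol of 9 (mixture at C7) | C=C(CO[Si](C)(C)C(C)(C)C)C(=O)O[C@@H](CCC(O)CO)/C(I)=C(\COC(C)=O)C(=O)OC | intermediate
11 | methyl (2Z,4S)-2-(acetoxymethyl)-4-((2-(((tert-butyldimethylsilyl)oxy)methyl)acryloyl)oxy)-3-iodo-7-oxohept-2-enoate | C=C(CO[Si](C)(C)C(C)(C)C)C(=O)O[C@@H](CCC=O)/C(I)=C(\COC(C)=O)C(=O)OC | intermediate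
12 | 6-((dimethylamino)methyl) derivative of 11 (Mannich base, mixture at C6) | C=C(CO[Si](C)(C)C(C)(C)C)C(=O)O[C@@H](CC(CN(C)C)C=O)/C(I)=C(\COC(C)=O)C(=O)OC | intermediate
13 | methyl (2Z,4S)-2-(acetoxymethyl)-4-((2-(((tert-butyldimethylsilyl)oxy)methyl)acryloyl)oxy)-6-formyl-3-iodohepta-2,6-dienoate | C=C(CO[Si](C)(C)C(C)(C)C)C(=O)O[C@@H](CC(=C)C=O)/C(I)=C(\COC(C)=O)C(=O)OC | intermediate
14 | 4-bromobut-1-yne | C#CCCBr | starting material
15 | (E)-(4-bromo-2-methylbut-1-en-1-yl)dimethylalane | C[Al](C)/C=C(\C)CCBr | intermediate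
16 | methyl (E)-5-bromo-3-methylpent-2-enoate | COC(=O)/C=C(\C)CCBr | intermediate
17 | (E)-5-bromo-3-methylpent-2-en-1-ol | OC/C=C(\C)CCBr | intermediate
18 | (E)-((5-bromo-3-methylpent-2-en-1-yl)oxy)triethylsilane | CC[Si](CC)(CC)OC/C=C(\C)CCBr | intermediate
19 | (E)-(3-methyl-5-((triethylsilyl)oxy)pent-3-en-1-yl)triphenylphosphonium bromide | CC[Si](CC)(CC)OC/C=C(\C)CC[P+](c1ccccc1)(c1ccccc1)c1ccccc1.[Br-] | intermediate
20 | (E)-(3-methyl-5-((triethylsilyl)oxy)pent-3-en-1-ylidene)triphenylphosphorane | CC[Si](CC)(CC)OC/C=C(\C)CC=P(c1ccccc1)(c1ccccc1)c1ccccc1 | intermediate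
21 | 12-O-triethylsilyl ether of 22 | C=C(CO[Si](C)(C)C(C)(C)C)C(=O)O[C@@H](CC(=C)/C=C\C/C(C)=C/CO[Si](CC)(CC)CC)/C(I)=C(\COC(C)=O)C(=O)OC | intermediate
22 | methyl (2Z,4S,7Z,10E)-2-(acetoxymethyl)-4-((2-(((tert-butyldimethylsilyl)oxy)methyl)acryloyl)oxy)-12-hydroxy-3-iodo-10-methyl-6-methylidenedodeca-2,7,10-trienoate | C=C(CO[Si](C)(C)C(C)(C)C)C(=O)O[C@@H](CC(=C)/C=C\C/C(C)=C/CO)/C(I)=C(\COC(C)=O)C(=O)OC | intermediate
23 | (2R,3R)-epoxy alcohol (4,5-epoxide installed; Z-diene intact) | C=C(CO[Si](C)(C)C(C)(C)C)C(=O)O[C@@H](CC(=C)/C=C\C[C@@]1(C)O[C@@H]1CO)/C(I)=C(\COC(C)=O)C(=O)OC | intermediate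
24 | bis-epoxy alcohol (cis-1,2- and trans-4,5-epoxides) | C=C(CO[Si](C)(C)C(C)(C)C)C(=O)O[C@@H](CC(=C)[C@H]1O[C@H]1C[C@@]1(C)O[C@@H]1CO)/C(I)=C(\COC(C)=O)C(=O)OC | intermediate
25 | bis-epoxy aldehyde (seco precursor: C6 aldehyde, C7 iodide) | C=C(CO[Si](C)(C)C(C)(C)C)C(=O)O[C@@H](CC(=C)[C@H]1O[C@H]1C[C@@]1(C)O[C@@H]1C=O)/C(I)=C(\COC(C)=O)C(=O)OC | intermediate
26 | ring-closed (6S)-hydroxy (E)-enoate, the ten-membered carbocycle before lactonization | C=C(CO[Si](C)(C)C(C)(C)C)C(=O)O[C@H]1CC(=C)[C@H]2O[C@H]2C[C@@]2(C)O[C@@H]2[C@@H](O)/C1=C(/COC(C)=O)C(=O)OC | intermediate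
27 | O-TBS ether of the target | C=C(CO[Si](C)(C)C(C)(C)C)C(=O)O[C@H]1CC(=C)[C@H]2O[C@H]2C[C@@]2(C)O[C@@H]2[C@H]2OC(=O)C(COC(C)=O)=C12 | intermediate
28 | (1R,2S,4R,5R,6S,8S)-13-acetoxy-1,2:4,5-diepoxy-8-((2-(hydroxymethyl)acryloyl)oxy)germacra-7(11),10(14)-dien-12,6-olide | C=C(CO)C(=O)O[C@H]1CC(=C)[C@H]2O[C@H]2C[C@@]2(C)O[C@@H]2[C@H]2OC(=O)C(COC(C)=O)=C12 | target

**Totals**
Total step count: 18. Longest linear sequence: 12 steps (steps 3–8 and 13–18).

**Steps most likely to fail**

1. Step 17. Ring closure may lose to oligomerization because nickel insertion and transmetalation at the tetrasubstituted iodide are slow. The aldehyde face selectivity at C6 may erode, and zerovalent nickel may open the vinyl epoxide. The fallback forms the C6–C7 bond between fragments and closes the ring by metathesis; it sets out from 20 and 13 and comes back at 27. Ylide 20 and formaldehyde give triethyl(((E)-3-methylhexa-2,5-dien-1-yl)oxy)silane F1, and PPTS in methanol gives (E)-3-methylhexa-2,5-dien-1-ol F2. Sharpless epoxidation with D-(−)-diethyl tartrate gives ((2R,3R)-3-allyl-3-methyloxiran-2-yl)methanol F3, and Dess–Martin oxidation gives (2S,3R)-3-allyl-3-methyloxirane-2-carbaldehyde F4. Enal 13 is methylenated with Ph3P=CH2 to the 2-substituted butadiene ester F5. Intermolecular coupling of F5 with F4 (CrCl2, catalytic NiCl2, DMSO) and lactonization give the open-chain butenolide F6, with C6 set by the same epoxide-based model. Ring-closing metathesis with a second-generation Hoveyda–Grubbs catalyst at high dilution joins the allyl group to the terminal vinyl of the diene and gives the macrocyclic Z-diene F7. Shi epoxidation under the conditions of step 15 then gives 27.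

2. Step 4. Geometric control may be lost in the capture of the iodoallenolate: formaldehyde may enter anti to C8, and that isomer then lactonizes. The fallback accepts this outcome and exchanges the oxidation levels of the two carbon substituents on C11; it sets out from 6 and comes back at 8. Without alkoxide direction (MgI2, CH2O, CH2Cl2), the adduct closes onto O8 to give (S)-5-(but-3-en-1-yl)-3-(hydroxymethyl)-4-iodofuran-2(5H)-one F8, in which the ring fixes the alkene geometry. Silylation (TESCl, imidazole) gives the triethylsilyl ether F9. Reduction with i-Bu2AlH and then NaBH4 opens the lactone to (2Z,4S)-3-iodo-2-(((triethylsilyl)oxy)methyl)octa-2,7-diene-1,4-diol F10, whose new CH2OH is cis to C8. Selective acetylation (AcCl, collidine) gives the primary acetate F11, and PPTS in methanol gives the diol F12. TEMPO with PhI(OAc)2 gives the aldehyde F13, NaClO2 gives the acid F14, and Me3SiCHN2 gives 8.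

3. Step 15. Site and face selectivity may be poor (attack on the 1,1-disubstituted alkene, weak enantiofacial discrimination on a flexible chain), and the esters may hydrolyse in the basic medium. The fallback moves this epoxidation to the macrocycle, where the ring conformation adds its own facial bias; it sets out from 23 and comes back at 27. Dess–Martin oxidation of 23 gives the dienyl epoxy aldehyde F15. Ring closure under the conditions of step 17 gives the macrocyclic Z-diene F7. Its only electron-rich alkene, the cis C1=C2 bond now held in the ring, is epoxidized last with the Shi ketone (either enantiomer, for matched double stereodifferentiation) or with dimethyldioxirane, to give 27.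

**Further compounds**
F1 | step 17 | triethyl(((E)-3-methylhexa-2,5-dien-1-yl)oxy)silane | CC[Si](CC)(CC)OC/C=C(\C)CC=C
F2 | step 17 | (E)-3-methylhexa-2,5-dien-1-ol | OC/C=C(\C)CC=C
F3 | step 17 | ((2R,3R)-3-allyl-3-methyloxiran-2-yl)methanol | C=CC[C@@]1(C)O[C@@H]1CO
F4 | step 17 | (2S,3R)-3-allyl-3-methyloxirane-2-carbaldehyde | C=CC[C@@]1(C)O[C@@H]1C=O
F5 | step 17 | methyl (2Z,4S)-2-(acetoxymethyl)-4-((2-(((tert-butyldimethylsilyl)oxy)methyl)acryloyl)oxy)-3-iodo-6-methylideneocta-2,7-dienoate | C=C(CO[Si](C)(C)C(C)(C)C)C(=O)O[C@@H](CC(=C)C=C)/C(I)=C(\COC(C)=O)C(=O)OC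
F6 | step 17 | open-chain butenolide: (S)-1-((S)-4-(acetoxymethyl)-2-((2R,3R)-3-allyl-3-methyloxiran-2-yl)-5-oxo-2,5-dihydrofuran-3-yl)-3-methylidenepent-4-en-1-yl 2-(((tert-butyldimethylsilyl)oxy)methyl)acrylate | C=C(CO[Si](C)(C)C(C)(C)C)C(=O)O[C@@H](CC(=C)C=C)C1=C(COC(C)=O)C(=O)O[C@@H]1[C@H]1O[C@]1(C)CC=C
F7 | step 17 | macrocyclic Z-diene: 1,2-deoxy (C1=C2) analogue of 27 | C=C(CO[Si](C)(C)C(C)(C)C)C(=O)O[C@H]1CC(=C)/C=C\C[C@@]2(C)O[C@@H]2[C@H]2OC(=O)C(COC(C)=O)=C12
F8 | step 4 | (S)-5-(but-3-en-1-yl)-3-(hydroxymethyl)-4-iodofuran-2(5H)-one | OCC1=C(I)[C@H](CCC=C)OC1=O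
F9 | step 4 | (S)-5-(but-3-en-1-yl)-4-iodo-3-(((triethylsilyl)oxy)methyl)furan-2(5H)-one | CC[Si](CC)(CC)OCC1=C(I)[C@H](CCC=C)OC1=O
F10 | step 4 | (2Z,4S)-3-iodo-2-(((triethylsilyl)oxy)methyl)octa-2,7-diene-1,4-diol | O[C@@H](CCC=C)/C(I)=C(\CO)CO[Si](CC)(CC)CC
F11 | step 4 | (2Z,4S)-4-hydroxy-3-iodo-2-(((triethylsilyl)oxy)methyl)octa-2,7-dien-1-yl acetate | O[C@@H](CCC=C)/C(I)=C(\COC(C)=O)CO[Si](CC)(CC)CC
F12 | step 4 | (2E,4S)-4-hydroxy-2-(hydroxymethyl)-3-iodoocta-2,7-dien-1-yl acetate | O[C@@H](CCC=C)/C(I)=C(\COC(C)=O)CO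
F13 | step 4 | (2Z,4S)-2-formyl-4-hydroxy-3-iodoocta-2,7-dien-1-yl acetate | O[C@@H](CCC=C)/C(I)=C(\COC(C)=O)C=O
F14 | step 4 | (2Z,4S)-2-(acetoxymethyl)-4-hydroxy-3-iodoocta-2,7-dienoic acid | O[C@@H](CCC=C)/C(I)=C(\COC(C)=O)C(=O)O
F15 | step 15 | dienyl epoxy aldehyde: 1,2-deoxy (C1=C2, Z) analogue of 25 | C=C(CO[Si](C)(C)C(C)(C)C)C(=O)O[C@@H](CC(=C)/C=C\C[C@@]1(C)O[C@@H]1C=O)/C(I)=C(\COC(C)=O)C(=O)OC
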